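## The problem

Target 24 is the 3,4-dimethoxybenzoate of a daucane diol: a cyclopentane (ring A) trans-fused to a cycloheptene (ring B), fifteen skeletal carbons in all. The numbering used throughout is: C1 the quaternary ring-fusion carbon with methyl C15; C2 and C3 the ring A methylenes; C4 the tertiary carbinol carbon with the isopropyl group; C5 the ring-fusion CH; C6 the ester-bearing CH; C7; C8 with methyl C14; C9; C10.

- **Stereocentres.** C1, C4, C5 and C6 are contiguous. H5 is trans to C15, the C4 hydroxyl is cis to C15, and the C6 oxygen is cis to H5 and therefore on the same face as the isopropyl group.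
- **Which centre controls which.** Only C1 is all-carbon and configurationally inert, so it is the one to set by asymmetric catalysis. C5 and C6 (addition to a C5=C6 olefin) and C4 (addition to a C4 ketone) can then be set on the rigid bicycle under the influence of the angular methyl.
- **Sensitive groups.** The aryl ester does not survive hydride or organometallic reagents, so it must come last. The trisubstituted C8=C9 olefin must neither migrate nor be attacked in oxidation steps. Once C4 is a ketone, H5 is enolisable and the C6 oxygen becomes a β-leaving group.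
- **Enabling feature.** Ring B is a cyclohepta-1,4-diene in disguise. C8=C9 is present, and C5(H)–C6(O) is the anti-Markovnikov hydrate of a C5=C6 olefin. A cyclohepta-1,4-diene with the quaternary carbon C1 at the end of the C5=C6–C7 unit is what a cis-divinylcyclopropane gives on [3,3] rearrangement.

## Retrosynthesis

**Ester C6–O.** Cutting the acyl–oxygen bond of 24 gives diol 21 and veratric acid 22. This cut comes first because every earlier reductive or organometallic step would destroy the ester. The forward reaction only has to distinguish a secondary from a hindered tertiary hydroxyl.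

**C4–isopropyl bond.** Diol 21 comes from silyl ether 20, and 20 from ketone 19 by addition of an isopropyl nucleophile. Carrying the isopropyl group from the start would put a stereocentre next to the olefin that must later be hydroborated and would complicate the diene used in the key step. As a ketone, masked as ketal 18 until needed, C4 is a symmetric spectator. The forward addition must come from the face of H5, away from C15.

**C14 oxidation level.** The methyl group of 18 is traced back through allylic alcohol 16 to methyl ester 15. The ester is not a detour: the carbenoid of the key step needs it as its acceptor group, and it deactivates C8=C9 during the hydroboration.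

**C5–H and C6–O.** Silyl ether 15 comes from alcohol 14, and 14 from diene ester 12 by hydroboration of C5=C6. This sets two stereocentres in one operation from C1 alone. It is done while C4 is still a symmetric dioxolane, so that the angular methyl is the only facial bias. Epoxide or ketone routes to the same centres would need separate control of C5.

**Key disconnection, C7–C8 and C1–C10.** Diene ester 12 is the [3,3] product of cis-divinylcyclopropane 11, which comes from vinyldiazoacetate 10 and the vinyl group of ketal diene 5. Two skeletal bonds, ring B and the quaternary centre are made from two achiral pieces of ten and five carbons. The forward step needs site selectivity for the terminal olefin, cis-selectivity in the cyclopropanation, and catalyst control of absolute configuration.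

**Diene 5.** The vinyl–ring bond is cut to bromo ketal 4, available from bromo enone 3 and ultimately from 3-methylcyclopent-2-en-1-one 1. A cross-coupling on the ketal avoids handling the acid- and polymerisation-prone free dienone.

**Diazo ester 10.** The vinyl group is unmasked from hydroxy diazo ester 8, which comes from diazo keto ester 7 and methyl acetoacetate 6. The diazo group is installed while the carbon is still an active methylene.

## Roads not taken

**Alternative 1: oxidopyrylium [5+2] cycloaddition.**
- Cut: C1–C10 and C5–C6, the two bonds joining ring B to ring A.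
- Forward key step: the ylide released with Et3N from 6-acetoxy-4-methyl-2H-pyran-3(6H)-one A2 adds across the C5=C1 bond of the enantiopure sulfinyl enone A1 to give the exo 8-oxabicyclo[3.2.1]octenone adduct A3.
- Merits: very convergent. It forms ring B, sets C1 and installs the C6 oxygen in one step, so A3 carries more of the target's stereochemical information than 12 does.
- Weak points: the dipolarophile is a tetrasubstituted olefin that must form a quaternary and a fully substituted carbon at once. The controller is a stoichiometric sulfoxide. The endgame is subtractive: desulfinylation with control of H5, cleavage of the C10–O bridge bond, removal of the C9 oxygen and transposition of C7=C8 to C8=C9, all before the C4 addition.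
- Comparison: against the richer key-step product of this alternative, the chosen plan sets an unhindered reacting olefin, catalytic enantiocontrol and an endgame that only adds (hydroboration, isopropyl) and reduces one ester.

**Alternative 2: conjugate vinylation and aldol.**
- Cut: C1–C2 and C4–C5, leaving ring B as the preformed dienone 3,6-dimethylcyclohepta-2,5-dien-1-one A4.
- Forward key step: a chiral NHC–copper catalyst (from Cu(OTf)2) adds a vinylalane to C1, and the aluminium enolate is trapped at C5 by the aldehyde that carries the isopropyl group, giving aldol A5.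
- Merits: catalytic asymmetric formation of the quaternary centre, all fifteen carbons assembled in one step, and the C6 oxygen and C8=C9 olefin already in place. On paper it is the shortest route.
- Weak points: ring A is still open. Closing C3–C4 requires the C4 ketone, which makes C5 the central carbon of a stereolabile 1,3-dicarbonyl. The closure must distinguish C4=O from C6=O and set the tertiary carbinol during ring formation. A4 is a skipped dienone prone to move into conjugation, and β,β-disubstituted cycloheptenones are demanding conjugate acceptors.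
- Comparison: the chosen plan accepts more steps (a silyl group on the C6 oxygen, the ester-to-methyl reduction) in exchange for setting C5, C6 and C4 on a closed, rigid bicycle under the control of C1.

Key step: step 7

Assumption: the sense of induction of the Rh2(DOSP)4 catalysts with monosubstituted alkenes is taken to hold for diene 5. On that model Rh2(S-DOSP)4 gives the (R) quaternary centre; if the sense proves opposite, Rh2(R-DOSP)4 is used with no other change.

Naming convention: azulene locants follow the target (azulene C3 = C4, C3a = C5, C4 = C6, C6 = C8, C8a = C1 of the skeletal numbering).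

## Route

Step 1
Reactants: 1 3-methylcyclopent-2-en-1-one
Product: 3 2-bromo-3-methylcyclopent-2-en-1-one, via trans-2,3-dibromo-3-methylcyclopentan-1-one 2 (not isolated)
Conditions: Br2, CH2Cl2, 0 °C; then Et3N, 0 °C → rt
Reagents that add atoms: bromine, BrBr
Why: Bromine addition to the enone followed by amine-induced dehydrobromination (loss of the acidic α-H and the tertiary β-bromide) is the standard α-bromination of cycloalkenones.

Step 2
Reactants: 3 2-bromo-3-methylcyclopent-2-en-1-one
Product: 4 6-bromo-7-methyl-1,4-dioxaspiro[4.4]non-6-ene
Conditions: HOCH2CH2OH, p-TsOH·H2O (cat.), benzene, reflux, Dean–Stark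
Reagents that add atoms: ethylene glycol, OCCO
Why: Acid-catalysed ketalisation with azeotropic removal of water; the α-bromine holds the olefin in place, so 2-bromoenones ketalise without double-bond migration.

Step 3
Reactants: 4 6-bromo-7-methyl-1,4-dioxaspiro[4.4]non-6-ene
Product: 5 6-ethenyl-7-methyl-1,4-dioxaspiro[4.4]non-6-ene
Conditions: Bu3SnCH=CH2, Pd(PPh3)4 (5 mol %), toluene, 100 °C; KF work-up, Et3N-treated silica
Reagents that add atoms: tributyl(vinyl)stannane, C=C[Sn](CCCC)(CCCC)CCCC
Why: Stille coupling of an alkenyl bromide under neutral conditions with zerovalent palladium; the ketal is untouched and the acid-sensitive diene is kept on base-washed silica.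

Step 4
Reactants: 6 methyl acetoacetate
Product: 7 methyl 2-diazo-3-oxobutanoate
Conditions: p-ABSA, Et3N, MeCN, 0 °C → rt
Reagents that add atoms: 4-acetamidobenzenesulfonyl azide, CC(=O)Nc1ccc(S(=O)(=O)N=[N+]=[N-])cc1
Why: Regitz diazo transfer to an active methylene compound.

Step 5
Reactants: 7 methyl 2-diazo-3-oxobutanoate
Product: 8 methyl 2-diazo-3-hydroxybutanoate (racemic)
Conditions: NaBH4, MeOH, 0 °C
Reagents that add atoms: none
Why: Borohydride reduces the ketone and leaves the diazo ester alone; the carbinol configuration is irrelevant because it is lost in the next step.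

Step 6
Reactants: 8 methyl 2-diazo-3-hydroxybutanoate
Product: 10 methyl 2-diazobut-3-enoate, via dichlorophosphate ester 9 (not isolated)
Conditions: POCl3, Et3N, CH2Cl2, 0 °C → rt; kept cold as a pentane solution and used at once
Reagents that add atoms: none
Why: Dehydration by phosphorylation and base-induced elimination is the standard route to vinyldiazoacetates; the product is used promptly because it slowly cyclises to a pyrazole.

Step 7
Reactants: 5 6-ethenyl-7-methyl-1,4-dioxaspiro[4.4]non-6-ene; 10 methyl 2-diazobut-3-enoate
Product: 12 methyl (8aR)-3,3-(ethylenedioxy)-8a-methyl-1,2,3,5,8,8a-hexahydroazulene-6-carboxylate, via cis-divinylcyclopropane 11 (not isolated)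
Conditions: Rh2(S-DOSP)4 (dirhodium tetrakis[(S)-N-(p-dodecylbenzenesulfonyl)prolinate], 1 mol %), pentane, −78 °C → rt, slow addition of 10 (1.5 equiv); then toluene, 90 °C
Reagents that add atoms: none
Why: The divalent-rhodium catalyst expels N2 from 10 to give a donor/acceptor vinylcarbenoid, which cyclopropanates the vinyl group of 5 (bonds C7–C8 and C6–C8) in a concerted, asynchronous step; the closest known reaction type is the formal [4+3] cycloaddition of such vinylcarbenoids with 1,3-dienes by tandem cyclopropanation and Cope rearrangement. Site selectivity comes from the substrate: the tetrasubstituted C1=C5 olefin is too hindered for this bulky carbenoid, so only the monosubstituted olefin reacts. Donor/acceptor carbenoids place the alkene substituent cis to the donor vinyl group, so 11 is the cis-divinylcyclopropane. On warming, 11 undergoes a [3,3]-sigmatropic shift through the boat transition state, the only one open to a cis-divinylcyclopropane; ring B is closed here by ring expansion of the three-membered ring, C1–C10 forming as C6–C8 breaks, and C8=C9 and C5=C6 appear in their final positions. Heating is needed because the C15 methyl on the Cope terminus points inward over the cyclopropane in the boat. The one new stereocentre, quaternary C1, is set indirectly: the chiral carboxylate ligands fix C6 and C8 of 11, and the boat geometry transfers that configuration to C1 stereospecifically. The step therefore needs high enantio- and cis-selectivity in the cyclopropanation, both of which this catalyst class provides with monosubstituted alkenes in hydrocarbon solvent at low temperature.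

Step 8
Reactants: 12 methyl (8aR)-3,3-(ethylenedioxy)-8a-methyl-1,2,3,5,8,8a-hexahydroazulene-6-carboxylate
Product: 14 methyl (3aS,4S,8aR)-3,3-(ethylenedioxy)-4-hydroxy-8a-methyl-1,2,3,3a,4,5,8,8a-octahydroazulene-6-carboxylate, via C6 alkylborane 13 (not isolated)
Conditions: BH3·SMe2 (1.2 equiv), THF, 0 °C → rt; then NaBO3·4H2O, THF/H2O, rt
Reagents that add atoms: sodium perborate tetrahydrate, [Na+].[O-]OB=O.O.O.O.O
Why: Hydroboration–oxidation: electrophilic borane selects C5=C6 over the ester-deactivated C8=C9, puts boron on the less substituted C6 and delivers H to C5 in a syn addition from the face opposite the angular C15 methyl, as with trisubstituted steroid olefins next to an angular methyl. The symmetric dioxolane at C4 offers no competing facial bias, and perborate oxidises C–B with retention without harming the ester, so 14 has the trans ring fusion with the C6 oxygen cis to H5.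

Step 9
Reactants: 14 methyl (3aS,4S,8aR)-3,3-(ethylenedioxy)-4-hydroxy-8a-methyl-1,2,3,3a,4,5,8,8a-octahydroazulene-6-carboxylate
Product: 15 methyl (3aS,4S,8aR)-4-(tert-butyldimethylsilyloxy)-3,3-(ethylenedioxy)-8a-methyl-1,2,3,3a,4,5,8,8a-octahydroazulene-6-carboxylate
Conditions: TBSCl, imidazole, DMAP (cat.), DMF, 40 °C
Reagents that add atoms: tert-butyldimethylsilyl chloride, CC(C)(C)[Si](C)(C)Cl
Why: Silylation of the only hydroxyl; the silyl ether survives hydride, buffered acid and organocerium reagents and is removed later by fluoride.

Step 10
Reactants: 15 methyl (3aS,4S,8aR)-4-(tert-butyldimethylsilyloxy)-3,3-(ethylenedioxy)-8a-methyl-1,2,3,3a,4,5,8,8a-octahydroazulene-6-carboxylate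
Product: 16 [(3aS,4S,8aR)-4-(tert-butyldimethylsilyloxy)-3,3-(ethylenedioxy)-8a-methyl-1,2,3,3a,4,5,8,8a-octahydroazulen-6-yl]methanol
Conditions: i-Bu2AlH (2.5 equiv), CH2Cl2, −78 °C → 0 °C; aq. sodium potassium tartrate
Reagents that add atoms: none
Why: 1,2-Reduction of the enoate to the primary allylic alcohol; ketal, silyl ether and olefin are inert to this hydride.

Step 11
Reactants: 16 [(3aS,4S,8aR)-4-(tert-butyldimethylsilyloxy)-3,3-(ethylenedioxy)-8a-methyl-1,2,3,3a,4,5,8,8a-octahydroazulen-6-yl]methanol
Product: 18 (3aS,4S,8aR)-4-(tert-butyldimethylsilyloxy)-3,3-(ethylenedioxy)-6,8a-dimethyl-1,2,3,3a,4,5,8,8a-octahydroazulene, via pyridinium allylic sulfate 17 (not isolated)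
Conditions: SO3·pyridine, THF, 0 °C → rt; then LiAlH4, THF, 0 °C → rt
Reagents that add atoms: none
Why: Allylic deoxygenation by sulfation and hydride displacement: hydride attacks the primary carbon of the sulfate monoester (SN2), so C8=C9 stays in place and C14 becomes the methyl group; ketal and silyl ether tolerate LiAlH4.

Step 12
Reactants: 18 (3aS,4S,8aR)-4-(tert-butyldimethylsilyloxy)-3,3-(ethylenedioxy)-6,8a-dimethyl-1,2,3,3a,4,5,8,8a-octahydroazulene
Product: 19 (3aS,4S,8aR)-4-(tert-butyldimethylsilyloxy)-6,8a-dimethyl-2,3a,4,5,8,8a-hexahydroazulen-3(1H)-one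
Conditions: PPTS (cat.), acetone/H2O (10:1), 45 °C
Reagents that add atoms: water, O
Why: Acid-catalysed ketal hydrolysis; cyclopentanone dioxolanes open easily because the carbonyl relieves eclipsing strain, so a buffered pyridinium acid should suffice and the secondary silyl ether and the C5 configuration (no base, weak acid) should be kept.

Step 13
Reactants: 19 (3aS,4S,8aR)-4-(tert-butyldimethylsilyloxy)-6,8a-dimethyl-2,3a,4,5,8,8a-hexahydroazulen-3(1H)-one
Product: 20 (3R,3aS,4S,8aR)-4-(tert-butyldimethylsilyloxy)-6,8a-dimethyl-3-(propan-2-yl)-1,2,3,3a,4,5,8,8a-octahydroazulen-3-ol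
Conditions: i-PrMgCl, CeCl3 (anhydrous, pre-stirred), THF, −78 °C → 0 °C
Reagents that add atoms: isopropylmagnesium chloride, CC(C)[Mg]Cl
Why: CeCl3-mediated 1,2-addition of the isopropyl reagent: the nucleophile should approach C4 from the face of H5, away from the C15 methyl that stands 1,3 and pseudo-axial over the other face of the cyclopentanone, which places the new hydroxyl cis to C15. The weakly basic trivalent-cerium reagent suppresses enolisation toward C5 and β-hydride reduction.

Step 14
Reactants: 20 (3R,3aS,4S,8aR)-4-(tert-butyldimethylsilyloxy)-6,8a-dimethyl-3-(propan-2-yl)-1,2,3,3a,4,5,8,8a-octahydroazulen-3-ol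
Product: 21 (3R,3aS,4S,8aR)-6,8a-dimethyl-3-(propan-2-yl)-1,2,3,3a,4,5,8,8a-octahydroazulene-3,4-diol
Conditions: Bu4NF, THF, rt → 45 °C
Reagents that add atoms: none
Why: Fluoride cleavage of the Si–O bond; the tertiary alcohol and the olefin are inert.

Step 15
Reactants: 21 (3R,3aS,4S,8aR)-6,8a-dimethyl-3-(propan-2-yl)-1,2,3,3a,4,5,8,8a-octahydroazulene-3,4-diol; 22 veratric acid (3,4-dimethoxybenzoic acid)
Product: 24 (3R,3aS,4S,8aR)-3-hydroxy-6,8a-dimethyl-3-(propan-2-yl)-1,2,3,3a,4,5,8,8a-octahydroazulen-4-yl 3,4-dimethoxybenzoate, via 3,4-dimethoxybenzoyl chloride 23 (not isolated)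
Conditions: 22, (COCl)2, DMF (cat.), CH2Cl2, 0 °C → rt, concentrate; then 21, Et3N, DMAP, CH2Cl2, 0 °C → rt
Reagents that add atoms: none
Why: Acid chloride formation and DMAP-catalysed acylation; the secondary C6 hydroxyl is acylated while the tertiary C4 hydroxyl, flanked by the isopropyl group, is not.

## Compound list

1 | 3-methylcyclopent-2-en-1-one | CC1=CC(=O)CC1 | starting material
2 | trans-2,3-dibromo-3-methylcyclopentan-1-one (racemic, one enantiomer drawn) | O=C1[C@@H](Br)[C@](C)(Br)CC1 | intermediate
3 | 2-bromo-3-methylcyclopent-2-en-1-one | CC1=C(Br)C(=O)CC1 | intermediate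
4 | 6-bromo-7-methyl-1,4-dioxaspiro[4.4]non-6-ene | CC1=C(Br)C2(CC1)OCCO2 | intermediate
5 | 6-ethenyl-7-methyl-1,4-dioxaspiro[4.4]non-6-ene | C=CC1=C(C)CCC12OCCO2 | intermediate
6 | methyl acetoacetate | CC(=O)CC(=O)OC | starting material
7 | methyl 2-diazo-3-oxobutanoate | CC(=O)C(=[N+]=[N-])C(=O)OC | intermediate
8 | methyl 2-diazo-3-hydroxybutanoate (racemic) | CC(O)C(=[N+]=[N-])C(=O)OC | intermediate
9 | methyl 2-diazo-3-(dichlorophosphoryloxy)butanoate (racemic) | CC(OP(=O)(Cl)Cl)C(=[N+]=[N-])C(=O)OC | intermediate
10 | methyl 2-diazobut-3-enoate | C=CC(=[N+]=[N-])C(=O)OC | intermediate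
11 | methyl (1S,2S)-1-ethenyl-2-(7-methyl-1,4-dioxaspiro[4.4]non-6-en-6-yl)cyclopropane-1-carboxylate | C=C[C@@]1(C(=O)OC)C[C@H]1C2=C(C)CCC23OCCO3 | intermediate
12 | methyl (8aR)-3,3-(ethylenedioxy)-8a-methyl-1,2,3,5,8,8a-hexahydroazulene-6-carboxylate | COC(=O)C1=CC[C@@]2(C)CCC3(OCCO3)C2=CC1 | intermediate
13 | C6 dihydroboryl adduct of 12 (boron at C6 and H5 on the face opposite C15) | COC(=O)C1=CC[C@@]2(C)CCC3(OCCO3)[C@@H]2[C@@H](B)C1 | intermediate
14 | methyl (3aS,4S,8aR)-3,3-(ethylenedioxy)-4-hydroxy-8a-methyl-1,2,3,3a,4,5,8,8a-octahydroazulene-6-carboxylate | COC(=O)C1=CC[C@@]2(C)CCC3(OCCO3)[C@@H]2[C@@H](O)C1 | intermediate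
15 | methyl (3aS,4S,8aR)-4-(tert-butyldimethylsilyloxy)-3,3-(ethylenedioxy)-8a-methyl-1,2,3,3a,4,5,8,8a-octahydroazulene-6-carboxylate | COC(=O)C1=CC[C@@]2(C)CCC3(OCCO3)[C@@H]2[C@@H](O[Si](C)(C)C(C)(C)C)C1 | intermediate
16 | [(3aS,4S,8aR)-4-(tert-butyldimethylsilyloxy)-3,3-(ethylenedioxy)-8a-methyl-1,2,3,3a,4,5,8,8a-octahydroazulen-6-yl]methanol | OCC1=CC[C@@]2(C)CCC3(OCCO3)[C@@H]2[C@@H](O[Si](C)(C)C(C)(C)C)C1 | intermediate
17 | pyridinium sulfate monoester of 16 | [O-]S(=O)(=O)OCC1=CC[C@@]2(C)CCC3(OCCO3)[C@@H]2[C@@H](O[Si](C)(C)C(C)(C)C)C1.c1cc[nH+]cc1 | intermediate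
18 | (3aS,4S,8aR)-4-(tert-butyldimethylsilyloxy)-3,3-(ethylenedioxy)-6,8a-dimethyl-1,2,3,3a,4,5,8,8a-octahydroazulene | CC1=CC[C@@]2(C)CCC3(OCCO3)[C@@H]2[C@@H](O[Si](C)(C)C(C)(C)C)C1 | intermediate
19 | (3aS,4S,8aR)-4-(tert-butyldimethylsilyloxy)-6,8a-dimethyl-2,3a,4,5,8,8a-hexahydroazulen-3(1H)-one | CC1=CC[C@@]2(C)CCC(=O)[C@@H]2[C@@H](O[Si](C)(C)C(C)(C)C)C1 | intermediate
20 | (3R,3aS,4S,8aR)-4-(tert-butyldimethylsilyloxy)-6,8a-dimethyl-3-(propan-2-yl)-1,2,3,3a,4,5,8,8a-octahydroazulen-3-ol | CC1=CC[C@@]2(C)CC[C@@](O)(C(C)C)[C@@H]2[C@@H](O[Si](C)(C)C(C)(C)C)C1 | intermediate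
21 | (3R,3aS,4S,8aR)-6,8a-dimethyl-3-(propan-2-yl)-1,2,3,3a,4,5,8,8a-octahydroazulene-3,4-diol | CC1=CC[C@@]2(C)CC[C@@](O)(C(C)C)[C@@H]2[C@@H](O)C1 | intermediate
22 | veratric acid (3,4-dimethoxybenzoic acid) | COc1ccc(C(=O)O)cc1OC | starting material
23 | 3,4-dimethoxybenzoyl chloride | COc1ccc(C(=O)Cl)cc1OC | intermediate
24 | (3R,3aS,4S,8aR)-3-hydroxy-6,8a-dimethyl-3-(propan-2-yl)-1,2,3,3a,4,5,8,8a-octahydroazulen-4-yl 3,4-dimethoxybenzoate | COc1ccc(C(=O)O[C@H]2CC(C)=CC[C@@]3(C)CC[C@@](O)(C(C)C)[C@H]23)cc1OC | target

## Step count and risks

Total steps: 15. Longest linear sequence: 12 (steps 1–3, then 7–15; the diazo arm, steps 4–6, then 7–15, is equally long).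

**Step 7 (key step).** The most likely shortfall is incomplete enantioselection. The reacting vinyl group of 5 is flanked by a 2,5-disubstituted cyclopentenyl ring, which is more crowded than the dienes on which the catalyst model rests. Attack of the carbenoid on a ketal oxygen or at its own vinylogous terminus would lower the yield, and the [3,3] shift may be slow because of the inward methyl. Fallback: enantiomeric purity is secured by covalent resolution instead of by the catalyst alone. Alcohol 14 of insufficient purity is esterified with (S)-2-methoxy-2-phenylacetic acid (DCC, DMAP, CH2Cl2) to give the (S)-2-methoxy-2-phenylacetate of 14, F1. The major diastereomer is purified by chromatography or crystallisation, and methanolysis (K2CO3, MeOH) returns 14 as a single enantiomer.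

**Step 8.** Borane may be consumed by the enoate (conjugate reduction or ester reduction), because C5=C6 lies between a quaternary carbon and the ketal and reacts slowly; facial selectivity may also be incomplete. Fallback from 12: epoxidation with mCPBA (NaHCO3, CH2Cl2, 0 °C), to which the enoate olefin is inert, should give the 5,6-epoxide of 12 with oxygen on the face opposite C15, F2. Reductive opening with Cp2TiCl (trivalent titanium, made in the flask from Cp2TiCl2 and Zn) and 1,4-cyclohexadiene in THF cleaves the C5–O bond to the tertiary radical and, after hydrogen-atom transfer, returns to the route at 14. The configuration at C5 then rests on hydrogen-atom delivery anti to C15, which is the weaker point of this fallback.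

**Step 12.** Conditions forcing enough to open the hindered ketal may also remove the silyl ether, or the freed ketone may enolise toward C5 (epimerisation, loss of the C6 oxygen). Fallback from 18: both groups are removed deliberately (aq. HCl, THF, 0 °C → rt) to give (3aS,4S,8aR)-4-hydroxy-6,8a-dimethyl-2,3a,4,5,8,8a-hexahydroazulen-3(1H)-one, F3. F3 is treated cold with excess i-PrMgCl/CeCl3. The first equivalent forms the C6 alkoxide, which is small and can deliver the reagent to its own face, the one required. This returns to the route at 21 and saves a step.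

**Step 13.** β-Hydride transfer from the isopropyl reagent (reduction) or enolisation may compete with addition to this crowded carbonyl, and the silyloxy group on C6 may erode facial selectivity. Fallback from 19: 2-propenylmagnesium bromide with CeCl3, a smaller sp2 nucleophile that cannot transfer a β-hydride, should give (3S,3aS,4S,8aR)-4-(tert-butyldimethylsilyloxy)-6,8a-dimethyl-3-(prop-1-en-2-yl)-1,2,3,3a,4,5,8,8a-octahydroazulen-3-ol, F4. Hydrogenation with H2 and RhCl(PPh3)3 in benzene, selective for the 1,1-disubstituted olefin over the trisubstituted ring olefin, returns to the route at 20.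

## Further compounds

F1 | step 7 | (S)-2-methoxy-2-phenylacetate ester of 14 | COC(=O)C1=CC[C@@]2(C)CCC3(OCCO3)[C@@H]2[C@@H](OC(=O)[C@@H](OC)c4ccccc4)C1
F2 | step 8 | 5,6-epoxide of 12, oxygen on the face opposite C15 | COC(=O)C1=CC[C@@]2(C)CCC3(OCCO3)[C@@]24O[C@H]4C1
F3 | step 12 | (3aS,4S,8aR)-4-hydroxy-6,8a-dimethyl-2,3a,4,5,8,8a-hexahydroazulen-3(1H)-one | CC1=CC[C@@]2(C)CCC(=O)[C@@H]2[C@@H](O)C1
F4 | step 13 | (3S,3aS,4S,8aR)-4-(tert-butyldimethylsilyloxy)-6,8a-dimethyl-3-(prop-1-en-2-yl)-1,2,3,3a,4,5,8,8a-octahydroazulen-3-ol | CC1=CC[C@@]2(C)CC[C@@](O)(C(C)=C)[C@@H]2[C@@H](O[Si](C)(C)C(C)(C)C)C1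
A1 | alternative 1 | (S)-3-methyl-2-(4-methylbenzenesulfinyl)cyclopent-2-en-1-one | CC1=C([S@@](=O)c2ccc(C)cc2)C(=O)CC1
A2 | alternative 1 | 6-acetoxy-4-methyl-2H-pyran-3(6H)-one (racemic) | CC(=O)OC1C=C(C)C(=O)CO1
A3 | alternative 1 | exo [5+2] cycloadduct (oxygen bridge C6–O–C10, C9 ketone, C7=C8) | O=C1CC[C@@]2(C)[C@]1([S@@](=O)c1ccc(C)cc1)[C@@H]3C=C(C)C(=O)[C@H]2O3
A4 | alternative 2 | 3,6-dimethylcyclohepta-2,5-dien-1-one | O=C1C=C(C)CC=C(C)C1
A5 | alternative 2 | trans-2,3-disubstituted cycloheptenone aldol | C=C[C@]1(C)CC=C(C)CC(=O)[C@H]1[C@@H](O)C(C)C
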